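# Balanophonin by ring contraction of a chiral flavanone: synthesis design

Compound numbers used throughout: starting materials 1, 5 and 14; flavanone 9; ring-contracted ester 11; target 16.

## The problem

Balanophonin (16) is a 2,3-dihydrobenzofuran neolignan. Ring A is fused to the oxygen ring through C3a and C7a and carries a methoxy group at C7 and an (E)-propenal chain at C5, para to the ring oxygen O1. C2 bears ring B (4-hydroxy-3-methoxyphenyl) and C3 a hydroxymethyl group. The only ring to be built is the five-membered O1–C2–C3–C3a–C7a ring, and with it the two adjacent stereocentres, C2 (R) and C3 (S), which are trans. Trans is the more stable arrangement, so one centre set in the absolute sense can direct the other: C3 can steer C2 whenever the C2–O1 bond is made, and C2 can steer C3 if the bond to C3 is formed anti to ring B or if C3 carries an acidifying carboxyl-level group. Three groups limit the chemistry. The enal is attacked by base, hydride, nucleophiles and oxidants, so it must come last. The free phenol of ring B is oxidised by hypervalent iodine and, as phenoxide, can open the benzylic C2–O1 bond through a quinone methide. Any C3–H that is α to a carbonyl group is at risk because O1 sits β to it and can be expelled. The enabling feature is the substitution at C3: it holds ring A carbon C3a and a one-carbon group that can be an ester, next to a C2 that holds ring B and O1. This is the array left when the aryl carbon C4a of a 2-arylchroman-4-one shifts from C4 to C3 and C4 leaves the ring as CO2Me, a change that does not touch C2.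

## Retrosynthesis

The C5–Cα bond of the propenal chain is cut first, taking 16 back to aryl bromide 13 and acrolein diethyl acetal 14. The forward reaction is a Heck coupling that gives acetal 15 and, with dilute acid, the enal. An alkene or aldehyde at C5 could not be carried through the route, because the oxidant of the key step would not spare a styrene and the later hydride and base would not spare an enal; a bromine atom is inert to all of them. The forward step must give the E alkene and must direct β-hydride elimination to the benzylic side.

Bromide 13 is related to ester 11 by two functional-group changes and no skeletal cut: cleavage of a tosylate on the ring B phenol (12 to 13) and reduction of the C3 ester (11 to 12). The tosylate serves the key step, where it shields the phenol from the oxidant and makes ring B electron-poor. It is removed after the reduction, because hot hydroxide would saponify the ester and invite expulsion of O1 from the enolate. It is removed before the Heck coupling, so that the enal never meets methoxide.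

In 11 the C3–C3a bond is cut and C3a is reconnected to the ester carbon, which returns to the ring as a ketone. This gives flavanone 9; the forward reaction runs through enol ether 10. Two neighbouring cuts were weighed. Cutting O1–C2 leads to open-chain 1,2-diaryl precursors in which C3 must be set alone. Cutting C2–C3 leads to two-component annulations in which both centres form at once. The C3–C3a cut removes one stereocentre and leaves the other as the β-carbon of an enone. The forward step must make ring A migrate in preference to ring B, must deliver the trans ester and must not ionise C2.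

Flavanone 9 is cut at the C2–aryl bond into chromone 4 and boronic acid 8. Compared with cyclisation of a 2'-hydroxychalcone, this cut creates the stereocentre under catalyst control in the C–C bond-forming step. The forward reaction must run close to neutral, since a flavanone enolate opens to the chalcone and racemises.

Chromone 4 is cut at O1–C2 and C2–C3. The C2 carbon comes from DMF dimethyl acetal through enaminone 3, made from bromoketone 2, which is the para-bromination product of commercial ketone 1. Boronic acid 8 comes from commercial phenol 5 by tosylation (6) and exchange of bromine for boron through pinacol boronate 7. Both branches use only routine aromatic chemistry.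

## Roads not taken

Alternative 1: The C2–aryl (ring B) and C3–C3a bonds are cut together, with no ring closure in the key step. The ring B aryllithium A1 would add to the (E)-alkenyl pinacol boronate A2 to give an ate complex. With Pd(OAc)2 and a chiral MandyPhos ligand, the ring A aryl bromide A3 would trigger a 1,2-metallate shift and give the anti boronic ester A4 with the C3 configuration of the target.
- Merits: three fragments are joined in one catalytic enantioselective step, and C3 is set directly by the catalyst.
- Weak points: with a β-substituted alkenyl boronate carrying pinacol on boron, direct transmetallation (plain cross-coupling) competes with the metallate shift. Bromide A3 is flanked by an ortho alkoxy group, which slows its entry. The boron-bearing centre of A4 is not the final C2: the C–B bond must be oxidised, both MOM groups removed and O1–C2 closed, so the C2 configuration is remade. Silyl removal, acetal hydrolysis and a two-carbon extension of the aldehyde follow.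
- Comparison: this road is more convergent than the chosen one and sets C3 by catalyst. The chosen plan offers in return a stereocentre (C2) that is made once and kept, and three operations after the key step.

Alternative 2: The O1–C2 and C2–C3 bonds are cut in a formal [4+1] annulation. With Cs2CO3 the ylide from benzylic sulfonium salt A6 (drawn with a C2-symmetric chiral thiolane) would add to the alkene carbon next to ring A in nitrovinylphenol A5, and the phenoxide would displace the sulfide at C2 to give A7.
- Merits: the ring and both stereocentres form in one step from two simple pieces, the trans relationship is inherent, and the same bromine handle is present.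
- Weak points: the ylide is only semi-stabilised, and in a stepwise Michael addition and ring closure the absolute sense depends on which step is selectivity-determining, so control by the chiral sulfide is not secure. The nitromethyl group of A7 must pass through the aldehyde level (Nef reaction) before reduction; at that level C3–H is acidic and O1 can be lost by β-elimination. The MOM group must finally be removed with acid from a para-alkoxybenzyl ether.
- Comparison: this road reaches the dihydrobenzofuran in fewer steps. The chosen plan offers in return absolute control in a conjugate addition of established scope and a C3 substituent that is born at the ester level and reduced in one step.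

Alternative 3: Only the O1–C2 bond is cut. DDQ (or Ag2O) would oxidise the ring B benzylic CH2 of diol A8 to para-quinone methide A9, and the ring A phenol would add to C2 trans to the hydroxymethyl group to give A10, which is identical with 13.
- Merits: ring B needs no protecting group, the stereorelay from C3 to C2 is thermodynamically sound, and the route would join the present one at 13 without the reduction and detosylation steps.
- Weak points: A8 holds two electron-rich phenols and two benzylic positions, and the oxidant must select the ring B CH2. The product A10 is still a para-hydroxybenzyl ether and can be oxidised further towards the benzofuran. The lone stereocentre of A8 must be made by auxiliary-based alkylation or asymmetric hydrogenation, which adds steps and, in the first case, stoichiometric chirality.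
- Comparison: this road is better in protecting-group economy. The chosen plan offers in return catalytic generation of chirality and a key oxidation in which ring B is masked and deactivated, so no choice between two phenols arises.

Key step: step 6

Assumption: the (R)-antipode of MeO-F12-BIPHEP, (R)-2,2'-bis[bis(3,4,5-trifluorophenyl)phosphino]-6,6'-dimethoxy-1,1'-biphenyl, is taken to give the (2R)-flavanone, by analogy with the sense in which (S)-biaryl diphosphine–rhodium catalysts give (S)-3-arylcyclohexanones; if the sense is reversed on this chromone, the (S)-ligand is used and nothing else changes.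

## Route

Step 1
Reactants: 1 2'-hydroxy-3'-methoxyacetophenone
Product: 2 1-(5-bromo-2-hydroxy-3-methoxyphenyl)ethanone
Conditions: NBS, MeCN, 0 °C to rt
Reagents that add atoms: N-bromosuccinimide, O=C1CCC(=O)N1Br
Why: Electrophilic aromatic bromination; the phenol directs to its para position (both ortho positions are occupied), as in the bromination of ortho-vanillin, and NBS in MeCN avoids the α-bromination of the methyl ketone that Br2 in acid would risk.

Step 2
Reactants: 2 1-(5-bromo-2-hydroxy-3-methoxyphenyl)ethanone
Product: 4 6-bromo-8-methoxy-4H-chromen-4-one, via enaminone 3 (not isolated)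
Conditions: Me2NCH(OMe)2, toluene, 100 °C; then conc. HCl, CH2Cl2, 40 °C
Reagents that add atoms: N,N-dimethylformamide dimethyl acetal, COC(OC)N(C)C
Why: Enaminone route to chromones: condensation at the acetyl methyl group, then acid-promoted conjugate addition of the phenol and loss of dimethylamine; the reagent carbon becomes C2.

Step 3
Reactants: 5 4-bromo-2-methoxyphenol
Product: 6 4-bromo-2-methoxyphenyl 4-methylbenzenesulfonate
Conditions: TsCl, Et3N, DMAP (cat.), CH2Cl2, 0 °C to rt
Reagents that add atoms: p-toluenesulfonyl chloride, Cc1ccc(cc1)S(Cl)(=O)=O
Why: O-Sulfonylation of a phenol; the tosylate is chosen because it survives palladium, rhodium, acid, trivalent iodine and borohydride, and because it withdraws electron density from ring B.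

Step 4
Reactants: 6 4-bromo-2-methoxyphenyl 4-methylbenzenesulfonate
Product: 8 [3-methoxy-4-(tosyloxy)phenyl]boronic acid, via pinacol boronate 7 (not isolated)
Conditions: B2pin2, Pd(dppf)Cl2 (cat.), KOAc, 1,4-dioxane, 85 °C; then NaIO4, NH4OAc, acetone/H2O, rt
Reagents that add atoms: bis(pinacolato)diboron, CC1(C)OB(OC1(C)C)B1OC(C)(C)C(C)(C)O1; water, O
Why: Miyaura borylation of the aryl bromide, in which the dppf-ligated catalyst does not insert into the aryl tosylate, followed by periodate cleavage of the pinacol unit to free the boronic acid needed for clean rhodium transmetallation.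

Step 5
Reactants: 4 6-bromo-8-methoxy-4H-chromen-4-one; 8 [3-methoxy-4-(tosyloxy)phenyl]boronic acid
Product: 9 (2R)-6-bromo-8-methoxy-2-[3-methoxy-4-(tosyloxy)phenyl]chroman-4-one
Conditions: [RhOH{(R)-MeO-F12-BIPHEP}]2 (cat.), toluene, H2O (few equiv), 25 °C
Reagents that add atoms: none
Why: Rhodium-catalysed asymmetric 1,4-addition of an arylboronic acid to a chromone (Hayashi–Miyaura reaction); the electron-poor diphosphine speeds aryl transfer so that the reaction runs near room temperature and close to neutral, which suppresses ring-opening of the flavanone, and the C2 stereocentre is set by the ligand (catalyst control), the aryl bromide being inert to monovalent rhodium.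

Step 6
Reactants: 9 (2R)-6-bromo-8-methoxy-2-[3-methoxy-4-(tosyloxy)phenyl]chroman-4-one
Product: 11 methyl (2R,3R)-5-bromo-7-methoxy-2-[3-methoxy-4-(tosyloxy)phenyl]-2,3-dihydro-1-benzofuran-3-carboxylate (trans), via enol ether 10 (not isolated)
Conditions: PhI(OAc)2, H2SO4, HC(OMe)3, rt
Reagents that add atoms: trimethyl orthoformate, COC(OC)OC; water, O
Why: This is the known oxidative 1,2-aryl shift of flavanones with trivalent iodine in trimethyl orthoformate, which gives methyl trans-2-aryl-2,3-dihydrobenzofuran-3-carboxylates. Acid and orthoformate turn the ketone of 9 into enol ether 10, whose C3 is attacked by the electrophilic iodine of PhI(OAc)2 on the face anti to ring B, and methanol adds to the resulting C4 oxocarbenium ion. The C4–C4a bond then lies antiperiplanar to the equatorial C3–iodine bond, and ring A carbon C4a moves from C4 to C3 through a bridged phenonium-type transition state as iodobenzene leaves; this forms the C3–C3a bond and leaves C4 outside the ring as a dialkoxycarbenium ion that work-up converts into CO2Me. The five-membered ring therefore arises by ring contraction of the six-membered one through this 1,2-shift, not by a new heteroatom cyclisation. The new C3 stereocentre is controlled by C2: anti attack of iodine followed by inversion at C3 places the ester trans to ring B, and because C3–H is α to the ester the trans isomer is also the thermodynamic one. C2 is never part of a cation or an enol, so the configuration from step 5 is kept. The step needs ring A to migrate in preference to ring B (isoflavone pathway) and to loss of the C2 proton (flavone pathway); the para-tosyloxy group makes ring B a poor migrating group and a poor stabiliser of positive charge at C2, while C4a is activated by the ortho oxygen O1.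

Step 7
Reactants: 11 methyl (2R,3R)-5-bromo-7-methoxy-2-[3-methoxy-4-(tosyloxy)phenyl]-2,3-dihydro-1-benzofuran-3-carboxylate
Product: 12 4-[(2R,3S)-5-bromo-3-(hydroxymethyl)-7-methoxy-2,3-dihydro-1-benzofuran-2-yl]-2-methoxyphenyl 4-methylbenzenesulfonate
Conditions: LiBH4, THF, 0 °C to rt
Reagents that add atoms: none
Why: Borohydride reduction of the methyl ester to the primary alcohol; LiBH4 leaves the aryl bromide and the aryl sulfonate alone, the low temperature keeps β-elimination of O1 from the ester enolate in check, and the C3 descriptor changes from R to S only through the priority rules.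

Step 8
Reactants: 12 4-[(2R,3S)-5-bromo-3-(hydroxymethyl)-7-methoxy-2,3-dihydro-1-benzofuran-2-yl]-2-methoxyphenyl 4-methylbenzenesulfonate
Product: 13 4-[(2R,3S)-5-bromo-3-(hydroxymethyl)-7-methoxy-2,3-dihydro-1-benzofuran-2-yl]-2-methoxyphenol
Conditions: KOH, MeOH, 60 °C; then aq. NH4Cl
Reagents that add atoms: none
Why: Basic solvolysis of the aryl sulfonate by attack at sulfur frees the phenol; it is done at the bromide stage because the enal would not survive methoxide, and any reversible opening of C2–O1 through the phenoxide should reclose intramolecularly to the trans ring under the direction of C3.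

Step 9
Reactants: 13 4-[(2R,3S)-5-bromo-3-(hydroxymethyl)-7-methoxy-2,3-dihydro-1-benzofuran-2-yl]-2-methoxyphenol; 14 acrolein diethyl acetal
Product: 16 balanophonin, (E)-3-[(2R,3S)-2-(4-hydroxy-3-methoxyphenyl)-3-(hydroxymethyl)-7-methoxy-2,3-dihydro-1-benzofuran-5-yl]prop-2-enal, via diethyl acetal 15 (not isolated)
Conditions: Pd(OAc)2 (cat.), n-Bu4NOAc, K2CO3, KCl, DMF, 90 °C; then 2 M HCl, rt
Reagents that add atoms: water, O
Why: Mizoroki–Heck coupling of the aryl bromide with acrolein diethyl acetal under ligand-free tetraalkylammonium acetate (Jeffery-type) conditions, which direct β-hydride elimination to the benzylic hydrogen and give the (E)-cinnamaldehyde acetal; brief treatment with dilute acid then unmasks the enal without touching the two stereocentres.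

## Compound list

1 | 2'-hydroxy-3'-methoxyacetophenone | CC(=O)c1cccc(OC)c1O | starting material
2 | 1-(5-bromo-2-hydroxy-3-methoxyphenyl)ethanone | CC(=O)c1cc(Br)cc(OC)c1O | intermediate
3 | (E)-1-(5-bromo-2-hydroxy-3-methoxyphenyl)-3-(dimethylamino)prop-2-en-1-one | CN(C)/C=C/C(=O)c1cc(Br)cc(OC)c1O | intermediate
4 | 6-bromo-8-methoxy-4H-chromen-4-one | COc1cc(Br)cc2c(=O)ccoc12 | intermediate
5 | 4-bromo-2-methoxyphenol | COc1cc(Br)ccc1O | starting material
6 | 4-bromo-2-methoxyphenyl 4-methylbenzenesulfonate | COc1cc(Br)ccc1OS(=O)(=O)c1ccc(C)cc1 | intermediate
7 | 2-methoxy-4-(4,4,5,5-tetramethyl-1,3,2-dioxaborolan-2-yl)phenyl 4-methylbenzenesulfonate | COc1cc(B2OC(C)(C)C(C)(C)O2)ccc1OS(=O)(=O)c1ccc(C)cc1 | intermediate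
8 | [3-methoxy-4-(tosyloxy)phenyl]boronic acid | COc1cc(B(O)O)ccc1OS(=O)(=O)c1ccc(C)cc1 | intermediate
9 | (2R)-6-bromo-8-methoxy-2-[3-methoxy-4-(tosyloxy)phenyl]chroman-4-one | COc1cc([C@H]2CC(=O)c3cc(Br)cc(OC)c3O2)ccc1OS(=O)(=O)c1ccc(C)cc1 | intermediate
10 | (2R)-6-bromo-4,8-dimethoxy-2-[3-methoxy-4-(tosyloxy)phenyl]-2H-chromene | COc1cc([C@H]2C=C(OC)c3cc(Br)cc(OC)c3O2)ccc1OS(=O)(=O)c1ccc(C)cc1 | intermediate
11 | methyl (2R,3R)-5-bromo-7-methoxy-2-[3-methoxy-4-(tosyloxy)phenyl]-2,3-dihydro-1-benzofuran-3-carboxylate (trans) | COc1cc([C@@H]2Oc3c(OC)cc(Br)cc3[C@H]2C(=O)OC)ccc1OS(=O)(=O)c1ccc(C)cc1 | intermediate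
12 | 4-[(2R,3S)-5-bromo-3-(hydroxymethyl)-7-methoxy-2,3-dihydro-1-benzofuran-2-yl]-2-methoxyphenyl 4-methylbenzenesulfonate | COc1cc([C@@H]2Oc3c(OC)cc(Br)cc3[C@H]2CO)ccc1OS(=O)(=O)c1ccc(C)cc1 | intermediate
13 | 4-[(2R,3S)-5-bromo-3-(hydroxymethyl)-7-methoxy-2,3-dihydro-1-benzofuran-2-yl]-2-methoxyphenol | COc1cc([C@@H]2Oc3c(OC)cc(Br)cc3[C@H]2CO)ccc1O | intermediate
14 | acrolein diethyl acetal (3,3-diethoxyprop-1-ene) | C=CC(OCC)OCC | starting material
15 | 4-[(2R,3S)-5-[(E)-3,3-diethoxyprop-1-enyl]-3-(hydroxymethyl)-7-methoxy-2,3-dihydro-1-benzofuran-2-yl]-2-methoxyphenol | COc1cc([C@@H]2Oc3c(OC)cc(/C=C/C(OCC)OCC)cc3[C@H]2CO)ccc1O | intermediate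
16 | balanophonin, (E)-3-[(2R,3S)-2-(4-hydroxy-3-methoxyphenyl)-3-(hydroxymethyl)-7-methoxy-2,3-dihydro-1-benzofuran-5-yl]prop-2-enal | COc1cc([C@@H]2Oc3c(OC)cc(/C=C/C=O)cc3[C@H]2CO)ccc1O | target

## Step count and risks

Total: 9 steps. Longest linear sequence: 7 steps (steps 1, 2, 5, 6, 7, 8, 9 from 1; the branch from 5 through steps 3 and 4 is equally long).

**Step 6 (key step).** The most likely failure is loss of chemoselectivity in the rearrangement. Migration of ring A may be slow, because C4a is activated only by the ortho oxygen while bromine and methoxy sit meta to it. Proton loss from C2 (flavone), α-methoxylation at C3, or acid-induced opening of the pyranone with erosion of the C2 configuration could then compete.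

Fallback, from 9 back to 11, is a Wolff ring contraction, which forms the same C3–C3a bond. Flavanone 9 is acylated at C3 (LiN(SiMe3)2, CF3CO2CH2CF3, THF, −78 °C) to the 3-trifluoroacetyl derivative of 9 in its enol form F1. Detrifluoroacetylative diazo transfer (MsN3, Et3N, H2O, MeCN) gives (2S)-6-bromo-3-diazo-8-methoxy-2-[3-methoxy-4-(tosyloxy)phenyl]chroman-4-one F2, in which the spatial arrangement at C2 is unchanged. Irradiation in MeOH contracts the ring through the ketene, and catalytic NaOMe in MeOH at 0 °C equilibrates the ester to trans 11.

**Step 5.** The most likely failure is loss of enantiomeric purity, either through incomplete face discrimination on a chromone carrying a methoxy group next to O1, or through reversible opening of the flavanone to the chalcone if the medium becomes basic. Protodeboronation of 8 would lower conversion.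

Fallback, from 2 back to 9, is a kinetic resolution. Ketone 2 is condensed (piperidine, EtOH, reflux; Claisen–Schmidt) with 4-formyl-2-methoxyphenyl 4-methylbenzenesulfonate F3, made from vanillin and TsCl, to give (E)-1-(5-bromo-2-hydroxy-3-methoxyphenyl)-3-[3-methoxy-4-(tosyloxy)phenyl]prop-2-en-1-one F4. NaOAc in refluxing EtOH closes it to racemic 6-bromo-8-methoxy-2-[3-methoxy-4-(tosyloxy)phenyl]chroman-4-one F5. Asymmetric transfer hydrogenation with RuCl(p-cymene)[(S,S)-TsDPEN] and HCO2H/Et3N should reduce the (2S)-ketone to (2S,4S)-6-bromo-8-methoxy-2-[3-methoxy-4-(tosyloxy)phenyl]chroman-4-ol F6 and leave 9 for separation.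

**Step 8.** The most likely failure is phenoxide-triggered opening of the C2–O1 bond to a quinone methide at 60 °C, followed by irreversible proton loss at C3 or loss of formaldehyde to a stilbene, in competition with the slow attack at sulfur.

Fallback, from 12 back to 15, changes both the order and the cleavage mechanism. Alcohol 12 is coupled with 14 under the palladium conditions of step 9, with a NaHCO3 work-up in place of acid, to give 4-[(2R,3S)-5-[(E)-3,3-diethoxyprop-1-enyl]-3-(hydroxymethyl)-7-methoxy-2,3-dihydro-1-benzofuran-2-yl]-2-methoxyphenyl 4-methylbenzenesulfonate F7. With the aryl bromide gone, the sulfonate is cleaved reductively with Mg in MeOH at room temperature to 15, which dilute HCl converts into 16.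

**Step 9.** The most likely failures are β-hydride elimination towards the acetal carbon (which after hydrolysis gives a saturated ester), early catalyst precipitation with the electron-rich bromide, and base-induced opening of the phenolic dihydrobenzofuran at 90 °C.

Fallback, from 13 back to 15, is a Suzuki–Miyaura coupling of 13 with commercial (E)-2-(3,3-diethoxyprop-1-enyl)-4,4,5,5-tetramethyl-1,3,2-dioxaborolane (Pd(dppf)Cl2, K3PO4, dioxane/H2O, 60 °C). The reagent fixes the position and geometry of the double bond and the temperature is lower; acid then converts 15 into 16 as before.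

## Further compounds

F1 | step 6 | 2-methoxy-4-[6-bromo-4-hydroxy-8-methoxy-3-(trifluoroacetyl)-2H-chromen-2-yl]phenyl 4-methylbenzenesulfonate, C2 arranged as in 9 (2S by the priority rules) | COc1cc([C@H]2C(C(=O)C(F)(F)F)=C(O)c3cc(Br)cc(OC)c3O2)ccc1OS(=O)(=O)c1ccc(C)cc1
F2 | step 6 | (2S)-6-bromo-3-diazo-8-methoxy-2-[3-methoxy-4-(tosyloxy)phenyl]chroman-4-one | COc1cc([C@H]2C(=[N+]=[N-])C(=O)c3cc(Br)cc(OC)c3O2)ccc1OS(=O)(=O)c1ccc(C)cc1
F3 | step 5 | 4-formyl-2-methoxyphenyl 4-methylbenzenesulfonate | COc1cc(C=O)ccc1OS(=O)(=O)c1ccc(C)cc1
F4 | step 5 | (E)-1-(5-bromo-2-hydroxy-3-methoxyphenyl)-3-[3-methoxy-4-(tosyloxy)phenyl]prop-2-en-1-one | COc1cc(/C=C/C(=O)c2cc(Br)cc(OC)c2O)ccc1OS(=O)(=O)c1ccc(C)cc1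
F5 | step 5 | racemic 6-bromo-8-methoxy-2-[3-methoxy-4-(tosyloxy)phenyl]chroman-4-one | COc1cc(C2CC(=O)c3cc(Br)cc(OC)c3O2)ccc1OS(=O)(=O)c1ccc(C)cc1
F6 | step 5 | (2S,4S)-6-bromo-8-methoxy-2-[3-methoxy-4-(tosyloxy)phenyl]chroman-4-ol (cis) | COc1cc([C@@H]2C[C@H](O)c3cc(Br)cc(OC)c3O2)ccc1OS(=O)(=O)c1ccc(C)cc1
F7 | step 8 | 4-[(2R,3S)-5-[(E)-3,3-diethoxyprop-1-enyl]-3-(hydroxymethyl)-7-methoxy-2,3-dihydro-1-benzofuran-2-yl]-2-methoxyphenyl 4-methylbenzenesulfonate | COc1cc([C@@H]2Oc3c(OC)cc(/C=C/C(OCC)OCC)cc3[C@H]2CO)ccc1OS(=O)(=O)c1ccc(C)cc1
F0 | step 9 | none | none
A1 | alternative 1 | 3-methoxy-4-(methoxymethoxy)phenyllithium | [Li]c1ccc(OCOC)c(OC)c1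
A2 | alternative 1 | tert-butyldimethylsilyl ether of (E)-3-(4,4,5,5-tetramethyl-1,3,2-dioxaborolan-2-yl)prop-2-en-1-ol | CC(C)(C)[Si](C)(C)OC/C=C/B1OC(C)(C)C(C)(C)O1
A3 | alternative 1 | 2-[3-bromo-5-methoxy-4-(methoxymethoxy)phenyl]-1,3-dioxolane | COCOc1c(Br)cc(cc1OC)C1OCCO1
A4 | alternative 1 | tert-butyl{(2S,3R)-2-[5-(1,3-dioxolan-2-yl)-3-methoxy-2-(methoxymethoxy)phenyl]-3-[3-methoxy-4-(methoxymethoxy)phenyl]-3-(4,4,5,5-tetramethyl-1,3,2-dioxaborolan-2-yl)propoxy}dimethylsilane (anti) | COCOc1ccc(cc1OC)[C@H](B2OC(C)(C)C(C)(C)O2)[C@H](CO[Si](C)(C)C(C)(C)C)c1cc(C2OCCO2)cc(OC)c1OCOC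
A5 | alternative 2 | 4-bromo-2-methoxy-6-[(E)-2-nitroethenyl]phenol | COc1cc(Br)cc(/C=C/[N+](=O)[O-])c1O
A6 | alternative 2 | (2R,5R)-1-[3-methoxy-4-(methoxymethoxy)benzyl]-2,5-dimethylthiolanium bromide | C[C@@H]1CC[C@@H](C)[S+]1Cc1ccc(OCOC)c(OC)c1.[Br-]
A7 | alternative 2 | (2R,3S)-5-bromo-7-methoxy-2-[3-methoxy-4-(methoxymethoxy)phenyl]-3-(nitromethyl)-2,3-dihydro-1-benzofuran (trans) | COc1cc([C@@H]2Oc3c(OC)cc(Br)cc3[C@H]2C[N+](=O)[O-])ccc1OCOC
A8 | alternative 3 | (2S)-2-(5-bromo-2-hydroxy-3-methoxyphenyl)-3-(4-hydroxy-3-methoxyphenyl)propan-1-ol | COc1cc(C[C@H](CO)c2cc(Br)cc(OC)c2O)ccc1O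
A9 | alternative 3 | 4-[(2S)-2-(5-bromo-2-hydroxy-3-methoxyphenyl)-3-hydroxypropylidene]-2-methoxycyclohexa-2,5-dien-1-one | COC1=CC(=C[C@H](CO)c2cc(Br)cc(OC)c2O)C=CC1=O
A10 | alternative 3 | 4-[(2R,3S)-5-bromo-3-(hydroxymethyl)-7-methoxy-2,3-dihydro-1-benzofuran-2-yl]-2-methoxyphenol (trans; identical with 13) | COc1cc([C@@H]2Oc3c(OC)cc(Br)cc3[C@H]2CO)ccc1O
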